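Left to late times, target and by-product keep meeting in the side step, so these flasks are judged where they are stopped, at 2.0 h.

    coupling partner + free catalyst ⇌ catalyst intermediate A (K1 = 2.01 L mol⁻¹, k1 = 32.5 L mol⁻¹ h⁻¹)
    catalyst intermediate A ⇌ catalyst intermediate B (K2 = 1.92, k2 = 21.4 h⁻¹)
    catalyst intermediate B → by-product + catalyst intermediate C (k3 = 4.58 h⁻¹)
    substrate + catalyst intermediate C ⇌ catalyst intermediate D (K4 = 0.954 L mol⁻¹, k4 = 50.8 L mol⁻¹ h⁻¹)
    catalyst intermediate D → free catalyst + target (k5 = 27.2 h⁻¹)
    target + by-product → side product (k6 = 2.30 L mol⁻¹ h⁻¹)

the same everywhere: coupling partner 0.750 M; free catalyst 25 mM; time 2.0 h

| flask | substrate |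
|---|---|
| north-west | 0.10 M |
| south-west | 0.15 M |
| south | 0.20 M |
| south-east | 0.30 M |
| west | 0.50 M |

* [target] at the end for north-west, south-west, south, south-east, west, in this order
* the shape of the row from first to last (hardly changes / rises, then falls / rises all the way / falls, then rises / falls all the way)

What do you count? Turns of the catalyst. Each turn makes one target, so target made, before any side step, is the catalyst charge times the turns finished.

How long is a turn? Add up the stays in each form, since in a steady cycle a form's amount per unit of flow is its stay. Catalyst intermediate B empties forward in 0.218 h. Catalyst intermediate A must supply that flow and what falls back, which takes 0.160 h. Free catalyst, with the coupling partner held at its charge, takes 0.147 h, and catalyst intermediate D 0.0368 h. Together that is 0.563 h, with no substrate in it. Catalyst intermediate C is different: at 0.10 M substrate its stay, returns from catalyst intermediate D counted, is 0.582 h, and it shrinks inversely with substrate.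

So which number matters? 0.103 M: the crossover substrate, the concentration at which a turn spends as long in catalyst intermediate C as in the other forms together. In that steady cycle, with the coupling partner held at its charge, the share of catalyst in catalyst intermediate C is the crossover substrate over the sum of crossover substrate and substrate.

And in logarithms? That same share is the slope of log turn rate against log substrate. Across the charges it runs from 0.507 to 0.171, still positive but shrinking, so I expect a row that rises all the way and flattens.

But substrate falls, and the catalyst starts at the beginning of a turn. What then? Those are my two rough allowances. I take substrate as its charge less 12.5 mM and subtract 0.5 turn, and I leave the side step out. That gives 0.0282 M, 0.0382 M, 0.0447 M, 0.0528 M and 0.0608 M.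

The forecast, lower than mine at the top, gives 0.03 M, 0.038 M, 0.043 M, 0.049 M and 0.055 M, a row that rises all the way: “the row keeps rising while flattening”.

The simulation gives 0.0300 M, 0.0382 M, 0.0440 M, 0.0515 M and 0.0592 M, a row that rises all the way.

At the end of north-west the unbound substrate, 67% of its charge, stands below the crossover substrate, the stays put 60.6% of the catalyst in catalyst intermediate C, and the flask holds 58.6% there, its resting state, against 15.9% in catalyst intermediate B. At the end of west the unbound substrate, 87% of its charge, stands at 4.19 crossover substrates, the same rule gives 19.3%, and catalyst intermediate C, now behind catalyst intermediate B, holds 18.7%.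

The numbers of this flask are made up.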